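**Retrosynthetic overview**
1. Target ⇐ its tris-silyl ether by one global desilylation; both arenes are bought with their oxygenation in place.
2. Exocyclic (Z)-C3=CH–Ar bond ⇐ Z-selective Horner–Wadsworth–Emmons olefination of an α-(diphenoxyphosphoryl) lactone with the protected aryl aldehyde.
3. The γ-lactone is the only ring made; it is closed by reduction and lactonisation of a γ-formyl ester, after the key C–C bond and before the olefination.
4. Key disconnection C3–C4, the two α-carbons of the 1,4-dioxygenated chain: chiral enamine of a 3-arylpropanal (donor) plus the electrophilic α-radical of a bromophosphonoacetate (enolonium equivalent, reversed polarity); this sets C4.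
5. 3-Arylpropanal ⇐ coniferaldehyde; bromide ⇐ ethyl (diphenoxyphosphoryl)acetate; aryl aldehyde ⇐ 3,4-dihydroxy-5-methoxybenzaldehyde.

Assumption: the three starting materials are bought as such; C2–C5 are the oxolan-2-one locants and "Z" means the aryl ring cis to the lactone C=O, as the SMILES requires.

**Route**

Step 1
Reactants: 1 (E)-3-(4-hydroxy-3-methoxyphenyl)prop-2-enal (coniferaldehyde)
Product: 2 (E)-3-[4-(tert-butyldimethylsilyloxy)-3-methoxyphenyl]prop-2-enal
Conditions: TBSCl (1.2 equiv), imidazole (2.5 equiv), DMF, 0 °C → rt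
Reagents that add atoms: tert-butyldimethylsilyl chloride, CC(C)(C)[Si](C)(C)Cl
Why: Imidazole-mediated silylation caps the phenol, which would otherwise scavenge the radical of step 4 and consume base in step 6; no stereocentre is formed.

Step 2
Reactants: 2 (E)-3-[4-(tert-butyldimethylsilyloxy)-3-methoxyphenyl]prop-2-enal
Product: 3 3-[4-(tert-butyldimethylsilyloxy)-3-methoxyphenyl]propanal
Conditions: diethyl 2,6-dimethyl-1,4-dihydropyridine-3,5-dicarboxylate (Hantzsch ester, 1.1 equiv), dibenzylammonium trifluoroacetate (5 mol %), THF, rt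
Reagents that add atoms: none
Why: Organocatalytic transfer hydrogenation: the iminium ion of the enal takes hydride at the β-carbon only, so the C=C bond is reduced while the aldehyde and silyl ether stay intact; no stereocentre is formed.

Step 3
Reactants: 4 ethyl 2-(diphenoxyphosphoryl)acetate
Product: 5 ethyl 2-bromo-2-(diphenoxyphosphoryl)acetate (racemic)
Conditions: NaH (1.0 equiv), THF, 0 °C; enolate cannulated into Br2 (1.0 equiv), THF, −78 °C
Reagents that add atoms: bromine, BrBr
Why: Electrophilic α-bromination of the sodium enolate, with inverse addition at −78 °C to keep enolate and monobromide apart and suppress dibromination; the racemate is sufficient because this carbon becomes sp2 in step 6.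

Step 4
Reactants: 3 3-[4-(tert-butyldimethylsilyloxy)-3-methoxyphenyl]propanal (2 equiv); 5 ethyl 2-bromo-2-(diphenoxyphosphoryl)acetate
Product: 8 (4R)-4-{[4-(tert-butyldimethylsilyloxy)-3-methoxyphenyl]methyl}-3-(diphenoxyphosphoryl)oxolan-2-one (C3 epimers), via formyl ester 6 (not isolated), via hydroxy ester 7 (not isolated)
Conditions: Ru(bpy)3Cl2 (0.5 mol %), (2S,5R)-2-tert-butyl-3,5-dimethylimidazolidin-4-one trifluoromethanesulfonate salt (20 mol %), 2,6-lutidine (2 equiv), DMF, 15 W fluorescent lamp, 23 °C; then EtOH, NaBH4, −40 °C, AcOH quench; then p-toluenesulfonic acid monohydrate (5 mol %), toluene, 50 °C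
Reagents that add atoms: none
Why: Proposed new method: the dual photoredox–enamine α-alkylation of aldehydes, known for bromomalonates, is extended to a bromophosphonoacetate; the reduced ruthenium photocatalyst cleaves the C–Br bond of 5 to an electrophilic α-ester α-phosphoryl radical (an enolonium equivalent), which adds to the E-enamine of 3 on the Re face, opposite the 5-methyl group of the (2S,5R)-imidazolidinone, so two carbons that are both normally enolate donors are joined and the new centre is R in 6–8 (the same spatial arrangement as 4S in the target, since P outranks O); the epimerisable formyl centre of 6 is locked by immediate reduction, and acid-catalysed lactonisation of 7 closes the five-membered ring.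

Step 5
Reactants: 9 3,4-dihydroxy-5-methoxybenzaldehyde
Product: 10 3,4-bis(tert-butyldimethylsilyloxy)-5-methoxybenzaldehyde
Conditions: TBSCl (2.5 equiv), imidazole (5 equiv), DMF, rt → 40 °C
Reagents that add atoms: tert-butyldimethylsilyl chloride, CC(C)(C)[Si](C)(C)Cl
Why: Imidazole-mediated bis-silylation of the catechol keeps the aldehyde electrophilic in step 6 (no deactivating phenoxide) and uses the same protecting group as ring A; no stereocentre is formed.

Step 6
Reactants: 8 (4R)-4-{[4-(tert-butyldimethylsilyloxy)-3-methoxyphenyl]methyl}-3-(diphenoxyphosphoryl)oxolan-2-one; 10 3,4-bis(tert-butyldimethylsilyloxy)-5-methoxybenzaldehyde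
Product: 11 (3Z,4S)-3-{[3,4-bis(tert-butyldimethylsilyloxy)-5-methoxyphenyl]methylidene}-4-{[4-(tert-butyldimethylsilyloxy)-3-methoxyphenyl]methyl}oxolan-2-one
Conditions: NaH (1.0 equiv), THF, 0 °C; then 10 (1.05 equiv), −78 → −20 °C
Reagents that add atoms: none
Why: Z-selective Horner–Wadsworth–Emmons olefination of the Ando type: with the electron-poor diphenyl phosphonate the kinetically formed syn adduct collapses faster than it reverts, placing the aryl group cis to the lactone carbonyl (3Z); the single equivalent of base is consumed by the phosphonate, so C4 (not acidic in 8, only γ-allylic in 11) is untouched.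

Step 7
Reactants: 11 (3Z,4S)-3-{[3,4-bis(tert-butyldimethylsilyloxy)-5-methoxyphenyl]methylidene}-4-{[4-(tert-butyldimethylsilyloxy)-3-methoxyphenyl]methyl}oxolan-2-one
Product: 12 (3Z,4S)-3-[(3,4-dihydroxy-5-methoxyphenyl)methylidene]-4-[(4-hydroxy-3-methoxyphenyl)methyl]oxolan-2-one (CNP0306014.1)
Conditions: HF·pyridine, THF/pyridine, 0 °C → rt, argon, amber glassware
Reagents that add atoms: none
Why: Fluoride-driven cleavage of the three aryl silyl ethers (Si–F bond formation) under weakly acidic, non-basic conditions avoids alkene migration or epimerisation at C4, Z→E equilibration and catechol autoxidation.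

**Compound list**
1 | (E)-3-(4-hydroxy-3-methoxyphenyl)prop-2-enal (coniferaldehyde) | COc1cc(/C=C/C=O)ccc1O | starting material
2 | (E)-3-[4-(tert-butyldimethylsilyloxy)-3-methoxyphenyl]prop-2-enal | COc1cc(/C=C/C=O)ccc1O[Si](C)(C)C(C)(C)C | intermediate
3 | 3-[4-(tert-butyldimethylsilyloxy)-3-methoxyphenyl]propanal | COc1cc(CCC=O)ccc1O[Si](C)(C)C(C)(C)C | intermediate
4 | ethyl 2-(diphenoxyphosphoryl)acetate | CCOC(=O)CP(=O)(Oc1ccccc1)Oc1ccccc1 | starting material
5 | ethyl 2-bromo-2-(diphenoxyphosphoryl)acetate (racemic) | CCOC(=O)C(Br)P(=O)(Oc1ccccc1)Oc1ccccc1 | intermediate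
6 | ethyl (3R)-4-[4-(tert-butyldimethylsilyloxy)-3-methoxyphenyl]-2-(diphenoxyphosphoryl)-3-formylbutanoate (C2 epimers) | COc1cc(C[C@H](C=O)C(C(=O)OCC)P(=O)(Oc2ccccc2)Oc2ccccc2)ccc1O[Si](C)(C)C(C)(C)C | intermediate
7 | ethyl (3R)-4-[4-(tert-butyldimethylsilyloxy)-3-methoxyphenyl]-2-(diphenoxyphosphoryl)-3-(hydroxymethyl)butanoate (C2 epimers) | COc1cc(C[C@H](CO)C(C(=O)OCC)P(=O)(Oc2ccccc2)Oc2ccccc2)ccc1O[Si](C)(C)C(C)(C)C | intermediate
8 | (4R)-4-{[4-(tert-butyldimethylsilyloxy)-3-methoxyphenyl]methyl}-3-(diphenoxyphosphoryl)oxolan-2-one (C3 epimers) | COc1cc(C[C@@H]2COC(=O)C2P(=O)(Oc2ccccc2)Oc2ccccc2)ccc1O[Si](C)(C)C(C)(C)C | intermediate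
9 | 3,4-dihydroxy-5-methoxybenzaldehyde | COc1cc(C=O)cc(O)c1O | starting material
10 | 3,4-bis(tert-butyldimethylsilyloxy)-5-methoxybenzaldehyde | COc1cc(C=O)cc(O[Si](C)(C)C(C)(C)C)c1O[Si](C)(C)C(C)(C)C | intermediate
11 | (3Z,4S)-3-{[3,4-bis(tert-butyldimethylsilyloxy)-5-methoxyphenyl]methylidene}-4-{[4-(tert-butyldimethylsilyloxy)-3-methoxyphenyl]methyl}oxolan-2-one | COc1cc(C[C@@H]2COC(=O)/C2=C\c2cc(O[Si](C)(C)C(C)(C)C)c(O[Si](C)(C)C(C)(C)C)c(OC)c2)ccc1O[Si](C)(C)C(C)(C)C | intermediate
12 | (3Z,4S)-3-[(3,4-dihydroxy-5-methoxyphenyl)methylidene]-4-[(4-hydroxy-3-methoxyphenyl)methyl]oxolan-2-one | COc1cc(C[C@@H]2COC(=O)/C2=C\c2cc(O)c(O)c(OC)c2)ccc1O | target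

**Step count and risks**
Total steps: 7. Longest linear sequence: 5 (steps 1, 2, 4, 6, 7); steps 3 and 5 are side branches.

Steps most likely to fail:

- **Step 4.** The bromophosphonoacetate is an untested radical precursor in this reaction, and the enantioselectivity and the survival of the diphenyl phosphonate through reduction are not assured. The fallback sets out from 3 and comes back at 8. Aldehyde 3 is reduced (NaBH4, EtOH) to 3-[4-(tert-butyldimethylsilyloxy)-3-methoxyphenyl]propan-1-ol F1. Ester exchange with 4, catalysed by 4-(dimethylamino)pyridine in refluxing toluene, gives 3-[4-(tert-butyldimethylsilyloxy)-3-methoxyphenyl]propyl 2-(diphenoxyphosphoryl)acetate F2. Diazo transfer (4-acetamidobenzenesulfonyl azide, 1,8-diazabicyclo[5.4.0]undec-7-ene, MeCN) gives 3-[4-(tert-butyldimethylsilyloxy)-3-methoxyphenyl]propyl 2-diazo-2-(diphenoxyphosphoryl)acetate F3. Its electrophilic dirhodium carbenoid, again the acetate α-carbon acting as acceptor, then inserts into the C–H bond β to the ester oxygen to close lactone 8. The catalyst is Rh2(S-PTTL)4 (dirhodium tetrakis[N-phthaloyl-(S)-tert-leucinate]) or its mirror image, whichever gives 4R, in CH2Cl2.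

- **Step 6.** Z-selectivity of a cyclic, α-branched phosphonate with an electron-rich aldehyde may be lower than for acyclic Ando reagents. The fallback sets out from 8 and comes back at 11. Kinetic control is abandoned: 8 and 10 are condensed with NaH in THF at rt, and the E-rich product, (3E,4S)-3-{[3,4-bis(tert-butyldimethylsilyloxy)-5-methoxyphenyl]methylidene}-4-{[4-(tert-butyldimethylsilyloxy)-3-methoxyphenyl]methyl}oxolan-2-one F4, is converted to 11 by triplet-sensitised E→Z photoisomerisation. Conditions are fac-Ir(ppy)3 (tris(2-phenylpyridinato)iridium, 1 mol %), MeCN, 450 nm LEDs. The Z isomer is expected to accumulate because the cis carbonyl twists its aryl ring out of conjugation; residual F4 is separated and recycled.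

- **Step 3.** Mono- versus dibromination of the active methylene may be hard to control. The fallback sets out from 4 and comes back at 5. Compound 4 is brominated exhaustively (NaH 2.2 equiv, Br2 2.2 equiv, THF) to ethyl 2,2-dibromo-2-(diphenoxyphosphoryl)acetate F5. This is then comproportionated with one further equivalent of 4 (catalytic Et3N, THF, 0 °C) by bromine transfer between the two active-methylene compounds, giving two equivalents of 5.

**Further compounds**
F1 | step 4 | 3-[4-(tert-butyldimethylsilyloxy)-3-methoxyphenyl]propan-1-ol | COc1cc(CCCO)ccc1O[Si](C)(C)C(C)(C)C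
F2 | step 4 | 3-[4-(tert-butyldimethylsilyloxy)-3-methoxyphenyl]propyl 2-(diphenoxyphosphoryl)acetate | COc1cc(CCCOC(=O)CP(=O)(Oc2ccccc2)Oc2ccccc2)ccc1O[Si](C)(C)C(C)(C)C
F3 | step 4 | 3-[4-(tert-butyldimethylsilyloxy)-3-methoxyphenyl]propyl 2-diazo-2-(diphenoxyphosphoryl)acetate | COc1cc(CCCOC(=O)C(=[N+]=[N-])P(=O)(Oc2ccccc2)Oc2ccccc2)ccc1O[Si](C)(C)C(C)(C)C
F4 | step 6 | (3E,4S)-3-{[3,4-bis(tert-butyldimethylsilyloxy)-5-methoxyphenyl]methylidene}-4-{[4-(tert-butyldimethylsilyloxy)-3-methoxyphenyl]methyl}oxolan-2-one | COc1cc(C[C@@H]2COC(=O)/C2=C/c2cc(O[Si](C)(C)C(C)(C)C)c(O[Si](C)(C)C(C)(C)C)c(OC)c2)ccc1O[Si](C)(C)C(C)(C)C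
F5 | step 3 | ethyl 2,2-dibromo-2-(diphenoxyphosphoryl)acetate | CCOC(=O)C(Br)(Br)P(=O)(Oc1ccccc1)Oc1ccccc1
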